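**Retrosynthetic overview**

- The target is a linear chain of seven oxygenated benzene rings (A to G) joined by six diaryl ether oxygens. It is reached last by cleaving all methyl ethers of a methyl-protected heptamer.
- The strategy rests on ring B. Its position 1 carries the oxygen to ring A, position 4 the oxygen to ring C, positions 3 and 5 carry hydroxyls, and positions 2 and 6 are CH. This 1,3,4,5-oxygen pattern is built from open-chain carbon by a [4+2] cycloaddition that forms the bonds between positions 1 and 2 and between positions 5 and 6, followed by aromatisation.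
- The diene is a 1-methoxy-1,3-bis(trimethylsilyloxy)butadiene with rings C to G on the oxygen of its second carbon. The dienophile is a 3-(2,4,6-trimethoxyphenoxy)propiolate (ring A), whose ester ends on position 6 of ring B and is then removed as CO2.
- The diene comes from the pentamer phenol (rings C to G) by O-alkylation with methyl 2-chloroacetoacetate and double silylation. The pentamer phenol comes from 3,4,5-trimethoxyphenol (ring G) by four rounds of Ullmann etherification and Baeyer–Villiger oxidation, adding rings F, E, D and C.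
- Ring B is the only ring constructed; rings G, F, E, D, C and A are purchased arenes.

Key step: step 14

Remarks:
- Rings are lettered A (2,4,6-trioxygenated end) to G (3,4,5-trioxygenated end). "Trimer-oxy", "tetramer-oxy" and "pentamer-oxy" mean the permethylated chains from ring G to ring E, to ring D and to ring C, bound through the oxygen on position 1 of ring E, ring D and ring C.
- A benzyl ester is chosen for the propiolate so that the carboxyl group on ring B can be freed by hydrogenolysis under neutral conditions.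
- 4-Bromo-3,5-dimethoxybenzaldehyde, 2-bromo-3,4,5-trimethoxybenzaldehyde and 2,4,6-trimethoxyphenol are taken as commercial.
- The target has no stereocentre. The double-bond geometry drawn for the silyl enol ethers is arbitrary and is erased on aromatisation.

**Route**

Step 1
Reactants: 1 3,4,5-trimethoxyphenol (ring G); 2 4-bromo-3,5-dimethoxybenzaldehyde
Product: 3 dimer aldehyde 3,5-dimethoxy-4-(3,4,5-trimethoxyphenoxy)benzaldehyde
Conditions: CuI (10 mol%), picolinic acid (20 mol%), K3PO4, DMSO, 90 °C, argon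
Reagents that add atoms: none
Why: Ullmann diaryl ether synthesis, in which the para-formyl group activates the C–Br bond toward the ligated copper phenoxide, the flanking methoxy groups are small, and the phenol has no ortho substituent.

Step 2
Reactants: 3 dimer aldehyde
Product: 5 dimer phenol 3,5-dimethoxy-4-(3,4,5-trimethoxyphenoxy)phenol, via dimer aryl formate 4 (not isolated)
Conditions: mCPBA, CH2Cl2, 0 °C to rt; aq. NaHCO3 wash; then Et3N (cat.), MeOH, rt
Reagents that add atoms: mCPBA, OOC(=O)c1cccc(Cl)c1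
Why: Baeyer–Villiger oxidation, in which the electron-rich aryl group migrates in preference to hydride (the standard conversion of alkoxy- and aryloxybenzaldehydes into phenols), followed by methanolysis of the aryl formate.

Step 3
Reactants: 5 dimer phenol; 2 4-bromo-3,5-dimethoxybenzaldehyde
Product: 6 trimer aldehyde 4-[3,5-dimethoxy-4-(3,4,5-trimethoxyphenoxy)phenoxy]-3,5-dimethoxybenzaldehyde
Conditions: CuI (10 mol%), picolinic acid (20 mol%), K3PO4, DMSO, 90 °C, argon
Reagents that add atoms: none
Why: Ullmann diaryl ether synthesis of the same kind as step 1, with an unhindered phenol (OH between two CH) and the formyl-activated bromide.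

Step 4
Reactants: 6 trimer aldehyde
Product: 8 trimer phenol 4-[3,5-dimethoxy-4-(3,4,5-trimethoxyphenoxy)phenoxy]-3,5-dimethoxyphenol, via trimer aryl formate 7 (not isolated)
Conditions: mCPBA, CH2Cl2, 0 °C to rt; aq. NaHCO3 wash; then Et3N (cat.), MeOH, rt
Reagents that add atoms: mCPBA, OOC(=O)c1cccc(Cl)c1
Why: Baeyer–Villiger oxidation with aryl migration as in step 2, followed by formate methanolysis.

Step 5
Reactants: 8 trimer phenol; 9 2-bromo-3,4,5-trimethoxybenzaldehyde (ring D)
Product: 10 tetramer aldehyde 3,4,5-trimethoxy-2-(trimer-oxy)benzaldehyde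
Conditions: CuI (10 mol%), picolinic acid (20 mol%), K3PO4, DMSO, 90 °C, argon
Reagents that add atoms: none
Why: Ullmann diaryl ether synthesis at a bromide ortho to a formyl group, the arrangement that makes 2-bromobenzaldehydes good partners for copper-catalysed phenol arylation.

Step 6
Reactants: 10 tetramer aldehyde
Product: 12 tetramer phenol 3,4,5-trimethoxy-2-(trimer-oxy)phenol, via tetramer aryl formate 11 (not isolated)
Conditions: mCPBA, CH2Cl2, 0 °C to rt; aq. NaHCO3 wash; then Et3N (cat.), MeOH, rt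
Reagents that add atoms: mCPBA, OOC(=O)c1cccc(Cl)c1
Why: Baeyer–Villiger oxidation in which the aryl group, carrying an ortho aryloxy and a para methoxy donor, migrates readily, followed by formate methanolysis.

Step 7
Reactants: 12 tetramer phenol; 2 4-bromo-3,5-dimethoxybenzaldehyde (ring C)
Product: 13 pentamer aldehyde 3,5-dimethoxy-4-(tetramer-oxy)benzaldehyde
Conditions: CuI (20 mol%), picolinic acid (40 mol%), K3PO4, DMSO, 100 °C, argon
Reagents that add atoms: none
Why: Ullmann diaryl ether synthesis as in steps 1 and 3, here with a phenol that has one ortho aryloxy group, a combination the picolinic acid system is designed to tolerate.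

Step 8
Reactants: 13 pentamer aldehyde
Product: 15 pentamer phenol 3,5-dimethoxy-4-(tetramer-oxy)phenol (free OH on position 1 of ring C), via pentamer aryl formate 14 (not isolated)
Conditions: mCPBA, CH2Cl2, 0 °C to rt; aq. NaHCO3 wash; then Et3N (cat.), MeOH, rt
Reagents that add atoms: mCPBA, OOC(=O)c1cccc(Cl)c1
Why: Baeyer–Villiger oxidation with aryl migration as in step 2, followed by formate methanolysis.

Step 9
Reactants: 15 pentamer phenol; 16 methyl 2-chloro-3-oxobutanoate
Product: 17 methyl 3-oxo-2-(pentamer-oxy)butanoate (racemic, configurationally labile)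
Conditions: K2CO3, acetone, reflux
Reagents that add atoms: none
Why: Williamson-type SN2 alkylation of the unhindered phenoxide at the doubly activated chloride of an α-chloro-β-ketoester, the usual entry to 2-aryloxyacetoacetates.

Step 10
Reactants: 17 methyl 3-oxo-2-(pentamer-oxy)butanoate
Product: 18 methyl (E)-2-(pentamer-oxy)-3-(trimethylsilyloxy)but-2-enoate
Conditions: Me3SiCl, Et3N, toluene, rt; filtration, concentration
Reagents that add atoms: chlorotrimethylsilane, C[Si](C)(C)Cl
Why: O-silylation of the enolised β-ketoester, the first stage of the standard two-stage preparation of 1,3-bis(silyloxy)dienes.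

Step 11
Reactants: 18 methyl (E)-2-(pentamer-oxy)-3-(trimethylsilyloxy)but-2-enoate
Product: 19 (1E)-1-methoxy-2-(pentamer-oxy)-1,3-bis(trimethylsilyloxy)buta-1,3-diene
Conditions: LiN(iPr)2, THF, −78 °C; Me3SiCl, −78 to 0 °C; hexane, filtration under argon; used crude
Reagents that add atoms: chlorotrimethylsilane, C[Si](C)(C)Cl
Why: Kinetic γ-deprotonation of the β-silyloxy enoate gives the extended ester enolate, which is silylated on oxygen to the ketene silyl acetal (silyl dienol ether formation).

Step 12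
Reactants: 20 2,4,6-trimethoxyphenol (ring A); 21 trichloroethylene
Product: 23 2-[(E)-1,2-dichloroethenyloxy]-1,3,5-trimethoxybenzene, via dichloroacetylene 22 (not isolated)
Conditions: K2CO3, DMF, 70 °C
Reagents that add atoms: none
Why: Base dehydrochlorinates trichloroethylene to dichloroacetylene in the flask and the phenoxide adds anti across it (nucleophilic addition to a haloalkyne), the established route to (E)-1,2-dichlorovinyl aryl ethers.

Step 13
Reactants: 23 2-[(E)-1,2-dichloroethenyloxy]-1,3,5-trimethoxybenzene; 24 benzyl chloroformate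
Product: 27 benzyl 3-(2,4,6-trimethoxyphenoxy)prop-2-ynoate, via chloroalkynyl aryl ether 25 (not isolated), via lithium aryloxyacetylide 26 (not isolated)
Conditions: n-BuLi (2.1 equiv), THF, −78 to −40 °C; then 24, −78 to 0 °C
Reagents that add atoms: none
Why: Deprotonation and β-elimination give the chloroalkyne, chlorine–lithium exchange gives the lithium aryloxyacetylide, and C-acylation by the chloroformate gives the ynoate (dichlorovinyl ether route to ynol ethers), all at temperatures where ortho-lithiation of the trimethoxyphenyl ring is slow.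

Step 14
Reactants: 19 (1E)-1-methoxy-2-(pentamer-oxy)-1,3-bis(trimethylsilyloxy)buta-1,3-diene; 27 benzyl 3-(2,4,6-trimethoxyphenoxy)prop-2-ynoate (3 equiv)
Product: 29 benzyl 2,4-dihydroxy-3-(pentamer-oxy)-6-(2,4,6-trimethoxyphenoxy)benzoate, via cyclohexadiene cycloadduct 28 (not isolated)
Conditions: toluene, 90 °C, sealed tube, argon; then 1 M HCl, THF, 0 °C to rt
Reagents that add atoms: none
Why: The diene, made electron-rich by two silyloxy groups, a methoxy group and an aryloxy group, adds to the ester-activated triple bond in a normal-demand [4+2] cycloaddition, either concerted and asynchronous or as a Mukaiyama–Michael addition followed by Dieckmann-type closure, and forms the bonds between positions 1 and 2 and between positions 5 and 6 of ring B. The closest known reaction type is the Diels–Alder/aromatisation of 1-alkoxy-1,3-bis(silyloxy)buta-1,3-dienes with acetylenic esters to 2,4-dihydroxybenzoates. Ring B closes as a six-membered carbocycle in the intermolecular [4+2] mode (6-exo-trig onto the ester carbon derived from the ketene acetal in the stepwise variant), and cycloadduct 28 aromatises on acid work-up by loss of methanol and the two silyl groups, because only its acetal carbon carries leaving groups, so that the oxygens end as free hydroxyls on positions 3 and 5 of ring B. The only new stereocentre, the acetal carbon of 28, forms as a racemate and is destroyed on aromatisation. The step needs head-to-tail regioselectivity, the CH2 terminus of the diene bonding to the aryloxy-bearing alkyne carbon; the ester makes that carbon the electrophilic β-position and the aryloxy oxygen polarises the triple bond in the same sense. An aryl ynol ether cannot fragment to a ketene by a retro-ene path, so 27 should tolerate the heating.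

Step 15
Reactants: 29 benzyl 2,4-dihydroxy-3-(pentamer-oxy)-6-(2,4,6-trimethoxyphenoxy)benzoate
Product: 31 heptamer diphenol 2-(pentamer-oxy)-5-(2,4,6-trimethoxyphenoxy)benzene-1,3-diol, via free benzoic acid 30 (not isolated)
Conditions: H2 (1 atm), 10% Pd/C, EtOAc–MeOH, rt; filtration; then DMSO, 110 °C, argon
Reagents that add atoms: none
Why: Hydrogenolysis of the benzyl ester frees a benzoic acid flanked by an aryloxy and a hydroxyl group with a para hydroxyl, which loses CO2 on warming through ipso-protonation (thermal protodecarboxylation as for 2,4,6-trihydroxybenzoic acids), while methyl and diaryl ethers are inert.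

Step 16
Reactants: 31 heptamer diphenol
Product: 32 target heptamer, all seventeen hydroxyls free
Conditions: BBr3 (about 45 equiv), CH2Cl2, −78 °C to rt, argon; ice/H2O quench; Sephadex LH-20 (MeOH), then reverse-phase HPLC under argon
Reagents that add atoms: none
Why: Lewis acid-mediated cleavage of aryl methyl ethers (BBr3 demethylation), in which bromide attacks the methyl group of each boron-complexed ether, while the diaryl ether bonds offer no sp3 carbon and should remain intact.

**Compound list**

1 | 3,4,5-trimethoxyphenol | COc1cc(O)cc(OC)c1OC | starting material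
2 | 4-bromo-3,5-dimethoxybenzaldehyde | COc1cc(C=O)cc(OC)c1Br | starting material
3 | dimer aldehyde, 3,5-dimethoxy-4-(3,4,5-trimethoxyphenoxy)benzaldehyde | O=Cc1cc(OC)c(Oc2cc(OC)c(OC)c(OC)c2)c(OC)c1 | intermediate
4 | dimer aryl formate | O=COc1cc(OC)c(Oc2cc(OC)c(OC)c(OC)c2)c(OC)c1 | intermediate (not isolated)
5 | dimer phenol, 3,5-dimethoxy-4-(3,4,5-trimethoxyphenoxy)phenol | Oc1cc(OC)c(Oc2cc(OC)c(OC)c(OC)c2)c(OC)c1 | intermediate
6 | trimer aldehyde (rings G, F and E) | O=Cc1cc(OC)c(Oc2cc(OC)c(Oc3cc(OC)c(OC)c(OC)c3)c(OC)c2)c(OC)c1 | intermediate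
7 | trimer aryl formate | O=COc1cc(OC)c(Oc2cc(OC)c(Oc3cc(OC)c(OC)c(OC)c3)c(OC)c2)c(OC)c1 | intermediate (not isolated)
8 | trimer phenol | Oc1cc(OC)c(Oc2cc(OC)c(Oc3cc(OC)c(OC)c(OC)c3)c(OC)c2)c(OC)c1 | intermediate
9 | 2-bromo-3,4,5-trimethoxybenzaldehyde | COc1cc(C=O)c(Br)c(OC)c1OC | starting material
10 | tetramer aldehyde, 3,4,5-trimethoxy-2-(trimer-oxy)benzaldehyde | O=Cc1cc(OC)c(OC)c(OC)c1Oc1cc(OC)c(Oc2cc(OC)c(Oc3cc(OC)c(OC)c(OC)c3)c(OC)c2)c(OC)c1 | intermediate
11 | tetramer aryl formate | O=COc1cc(OC)c(OC)c(OC)c1Oc1cc(OC)c(Oc2cc(OC)c(Oc3cc(OC)c(OC)c(OC)c3)c(OC)c2)c(OC)c1 | intermediate (not isolated)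
12 | tetramer phenol, 3,4,5-trimethoxy-2-(trimer-oxy)phenol | Oc1cc(OC)c(OC)c(OC)c1Oc1cc(OC)c(Oc2cc(OC)c(Oc3cc(OC)c(OC)c(OC)c3)c(OC)c2)c(OC)c1 | intermediate
13 | pentamer aldehyde, 3,5-dimethoxy-4-(tetramer-oxy)benzaldehyde | O=Cc1cc(OC)c(Oc2cc(OC)c(OC)c(OC)c2Oc2cc(OC)c(Oc3cc(OC)c(Oc4cc(OC)c(OC)c(OC)c4)c(OC)c3)c(OC)c2)c(OC)c1 | intermediate
14 | pentamer aryl formate | O=COc1cc(OC)c(Oc2cc(OC)c(OC)c(OC)c2Oc2cc(OC)c(Oc3cc(OC)c(Oc4cc(OC)c(OC)c(OC)c4)c(OC)c3)c(OC)c2)c(OC)c1 | intermediate (not isolated)
15 | pentamer phenol, 3,5-dimethoxy-4-(tetramer-oxy)phenol | Oc1cc(OC)c(Oc2cc(OC)c(OC)c(OC)c2Oc2cc(OC)c(Oc3cc(OC)c(Oc4cc(OC)c(OC)c(OC)c4)c(OC)c3)c(OC)c2)c(OC)c1 | intermediate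
16 | methyl 2-chloro-3-oxobutanoate | COC(=O)C(Cl)C(C)=O | starting material
17 | methyl 3-oxo-2-(pentamer-oxy)butanoate (racemic) | COC(=O)C(Oc1cc(OC)c(Oc2cc(OC)c(OC)c(OC)c2Oc2cc(OC)c(Oc3cc(OC)c(Oc4cc(OC)c(OC)c(OC)c4)c(OC)c3)c(OC)c2)c(OC)c1)C(C)=O | intermediate
18 | methyl (E)-2-(pentamer-oxy)-3-(trimethylsilyloxy)but-2-enoate | COC(=O)/C(Oc1cc(OC)c(Oc2cc(OC)c(OC)c(OC)c2Oc2cc(OC)c(Oc3cc(OC)c(Oc4cc(OC)c(OC)c(OC)c4)c(OC)c3)c(OC)c2)c(OC)c1)=C(/C)O[Si](C)(C)C | intermediate
19 | (1E)-1-methoxy-2-(pentamer-oxy)-1,3-bis(trimethylsilyloxy)buta-1,3-diene | C=C(O[Si](C)(C)C)/C(Oc1cc(OC)c(Oc2cc(OC)c(OC)c(OC)c2Oc2cc(OC)c(Oc3cc(OC)c(Oc4cc(OC)c(OC)c(OC)c4)c(OC)c3)c(OC)c2)c(OC)c1)=C(/OC)O[Si](C)(C)C | intermediate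
20 | 2,4,6-trimethoxyphenol | COc1cc(OC)c(O)c(OC)c1 | starting material
21 | trichloroethylene | ClC=C(Cl)Cl | starting material
22 | dichloroacetylene | ClC#CCl | intermediate (not isolated)
23 | 2-[(E)-1,2-dichloroethenyloxy]-1,3,5-trimethoxybenzene | Cl/C=C(Cl)\Oc1c(OC)cc(OC)cc1OC | intermediate
24 | benzyl chloroformate | O=C(Cl)OCc1ccccc1 | starting material
25 | 2-(chloroethynyloxy)-1,3,5-trimethoxybenzene | ClC#COc1c(OC)cc(OC)cc1OC | intermediate (not isolated)
26 | lithium (2,4,6-trimethoxyphenoxy)acetylide | [Li]C#COc1c(OC)cc(OC)cc1OC | intermediate (not isolated)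
27 | benzyl 3-(2,4,6-trimethoxyphenoxy)prop-2-ynoate | O=C(OCc1ccccc1)C#COc1c(OC)cc(OC)cc1OC | intermediate
28 | benzyl 6-methoxy-5-(pentamer-oxy)-2-(2,4,6-trimethoxyphenoxy)-4,6-bis(trimethylsilyloxy)cyclohexa-1,4-diene-1-carboxylate (racemic) | COC1(O[Si](C)(C)C)C(Oc2cc(OC)c(Oc3cc(OC)c(OC)c(OC)c3Oc3cc(OC)c(Oc4cc(OC)c(Oc5cc(OC)c(OC)c(OC)c5)c(OC)c4)c(OC)c3)c(OC)c2)=C(O[Si](C)(C)C)CC(Oc2c(OC)cc(OC)cc2OC)=C1C(=O)OCc1ccccc1 | intermediate (not isolated)
29 | benzyl 2,4-dihydroxy-3-(pentamer-oxy)-6-(2,4,6-trimethoxyphenoxy)benzoate | COc1cc(OC)c(Oc2cc(O)c(Oc3cc(OC)c(Oc4cc(OC)c(OC)c(OC)c4Oc4cc(OC)c(Oc5cc(OC)c(Oc6cc(OC)c(OC)c(OC)c6)c(OC)c5)c(OC)c4)c(OC)c3)c(O)c2C(=O)OCc2ccccc2)c(OC)c1 | intermediate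
30 | 2,4-dihydroxy-3-(pentamer-oxy)-6-(2,4,6-trimethoxyphenoxy)benzoic acid | COc1cc(OC)c(Oc2cc(O)c(Oc3cc(OC)c(Oc4cc(OC)c(OC)c(OC)c4Oc4cc(OC)c(Oc5cc(OC)c(Oc6cc(OC)c(OC)c(OC)c6)c(OC)c5)c(OC)c4)c(OC)c3)c(O)c2C(=O)O)c(OC)c1 | intermediate (not isolated)
31 | heptamer diphenol, 2-(pentamer-oxy)-5-(2,4,6-trimethoxyphenoxy)benzene-1,3-diol | COc1cc(OC)c(Oc2cc(O)c(Oc3cc(OC)c(Oc4cc(OC)c(OC)c(OC)c4Oc4cc(OC)c(Oc5cc(OC)c(Oc6cc(OC)c(OC)c(OC)c6)c(OC)c5)c(OC)c4)c(OC)c3)c(O)c2)c(OC)c1 | intermediate
32 | CNP0304148.0, heptamer with seventeen free hydroxyls | Oc1cc(O)c(Oc2cc(O)c(Oc3cc(O)c(Oc4cc(O)c(O)c(O)c4Oc4cc(O)c(Oc5cc(O)c(Oc6cc(O)c(O)c(O)c6)c(O)c5)c(O)c4)c(O)c3)c(O)c2)c(O)c1 | target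

**Step count**

Total: 16 steps. Longest linear sequence: 14 steps (steps 1 to 11, then 14 to 16); the ynoate branch is steps 12 and 13.

**Steps most likely to fail**

Step 14 (key cycloaddition).
- What may go wrong: the aryloxy oxygen donates into the triple bond and lowers its reactivity, so the diene may lose or shift its silyl groups before it adds. In a stepwise pathway the Michael adduct may also expel aryloxide instead of closing the ring.
- Fallback: ring B is bought as an arene and the chain is extended by the chemistry of steps 1 to 8.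
- It sets out from pentamer phenol 15. Ullmann coupling with 2 under the conditions of step 7 would give the hexamer aldehyde F1 (rings G to B).
- mCPBA oxidation through the hexamer aryl formate F2 and methanolysis would give the hexamer phenol F3.
- Ullmann coupling of F3 with commercial 2-bromo-3,5-dimethoxybenzaldehyde, whose bromide is activated by the ortho formyl group as in step 5, would give the heptamer aldehyde F4 with the formyl group on position 2 of ring A.
- Baeyer–Villiger oxidation through the heptamer aryl formate F5 would give the heptamer phenol F6, which has the full oxygen pattern of the target with sixteen methyl ethers.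
- BBr3 cleavage as in step 16 brings the fallback back to the route at target 32.

Step 7 (Ullmann coupling at the doubly ortho-substituted bromide with an ortho-substituted phenol; the same issue applies in milder form to steps 1 and 3).
- What may go wrong: slow reaction of the hindered C–Br bond at copper, with hydrodebromination of 2 and recovery of the phenol.
- Fallback: the C–O bond formation is moved from copper to palladium catalysis. The ether then forms by reductive elimination from an aryl(aryloxo)palladium complex, which bulky biarylphosphines accelerate for ortho-substituted and electron-poor aryl groups.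
- It sets out from 12 and 2 and would use Pd(OAc)2, 2-di-tert-butylphosphino-2′,4′,6′-triisopropylbiphenyl and K3PO4 in toluene at 100 °C (Buchwald–Hartwig-type etherification).
- It comes back to the route at pentamer aldehyde 13 without any new compound.

Step 16 (cleavage of fifteen methyl ethers).
- What may go wrong: incomplete demethylation giving mixtures of partial methyl ethers, and oxidative loss of the free polyphenol during isolation.
- Fallback: capture and release through the peracetate. It sets out from 31 and comes back at 32.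
- After the BBr3 treatment and quench, the crude polyphenol 32 would be acetylated without isolation (Ac2O, pyridine, rt) to the heptadecaacetate F7.
- F7 should be stable to air and to silica, so partially methylated material can be separated and resubmitted.
- Acid methanolysis (HCl in MeOH, generated from a little acetyl chloride, rt, argon) would then release 32 under non-oxidising conditions.

**Further compounds**

F1 | step 14 | hexamer aldehyde (rings G to B), 3,5-dimethoxy-4-(pentamer-oxy)benzaldehyde | O=Cc1cc(OC)c(Oc2cc(OC)c(Oc3cc(OC)c(OC)c(OC)c3Oc3cc(OC)c(Oc4cc(OC)c(Oc5cc(OC)c(OC)c(OC)c5)c(OC)c4)c(OC)c3)c(OC)c2)c(OC)c1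
F2 | step 14 | hexamer aryl formate | O=COc1cc(OC)c(Oc2cc(OC)c(Oc3cc(OC)c(OC)c(OC)c3Oc3cc(OC)c(Oc4cc(OC)c(Oc5cc(OC)c(OC)c(OC)c5)c(OC)c4)c(OC)c3)c(OC)c2)c(OC)c1
F3 | step 14 | hexamer phenol, 3,5-dimethoxy-4-(pentamer-oxy)phenol | Oc1cc(OC)c(Oc2cc(OC)c(Oc3cc(OC)c(OC)c(OC)c3Oc3cc(OC)c(Oc4cc(OC)c(Oc5cc(OC)c(OC)c(OC)c5)c(OC)c4)c(OC)c3)c(OC)c2)c(OC)c1
F4 | step 14 | heptamer aldehyde, formyl group on position 2 of ring A, all hydroxyls as methyl ethers | COc1cc(C=O)c(Oc2cc(OC)c(Oc3cc(OC)c(Oc4cc(OC)c(OC)c(OC)c4Oc4cc(OC)c(Oc5cc(OC)c(Oc6cc(OC)c(OC)c(OC)c6)c(OC)c5)c(OC)c4)c(OC)c3)c(OC)c2)c(OC)c1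
F5 | step 14 | heptamer aryl formate, formate on the oxygen at position 2 of ring A | COc1cc(OC=O)c(Oc2cc(OC)c(Oc3cc(OC)c(Oc4cc(OC)c(OC)c(OC)c4Oc4cc(OC)c(Oc5cc(OC)c(Oc6cc(OC)c(OC)c(OC)c6)c(OC)c5)c(OC)c4)c(OC)c3)c(OC)c2)c(OC)c1
F6 | step 14 | heptamer phenol, free hydroxyl on position 2 of ring A, sixteen methyl ethers | COc1cc(O)c(Oc2cc(OC)c(Oc3cc(OC)c(Oc4cc(OC)c(OC)c(OC)c4Oc4cc(OC)c(Oc5cc(OC)c(Oc6cc(OC)c(OC)c(OC)c6)c(OC)c5)c(OC)c4)c(OC)c3)c(OC)c2)c(OC)c1
F0 | step 7 | none | none
F7 | step 16 | heptadecaacetate of the target | CC(=O)Oc1cc(OC(C)=O)c(Oc2cc(OC(C)=O)c(Oc3cc(OC(C)=O)c(Oc4cc(OC(C)=O)c(OC(C)=O)c(OC(C)=O)c4Oc4cc(OC(C)=O)c(Oc5cc(OC(C)=O)c(Oc6cc(OC(C)=O)c(OC(C)=O)c(OC(C)=O)c6)c(OC(C)=O)c5)c(OC(C)=O)c4)c(OC(C)=O)c3)c(OC(C)=O)c2)c(OC(C)=O)c1
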